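**Retrosynthetic overview**
1. Oxane ring B comes last: 28 ⇐ lactone 26 by Petasis methylenation of C2=O, and 26 ⇐ hexenoic acid 25 by 6-endo bromolactonisation (forms O1–C6 and C5–Br).
2. Ring A substituents are relayed from cyclohexane C1. C3–Br comes from SN2 inversion of an axial alcohol, and C4(CH3)(Cl) from axial methylation of a 2-chloro enolate, both starting from 2-chlorocyclohexenone 18.
3. Ring A itself: cutting cyclohexane C1–C2 and C4–C5 leads to the acyclic enal ester 13. In the forward direction, one amine-catalysed domino Michael/aldol condensation closes a temporary γ-lactone and ring A together.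
4. Enabling feature: the hydroxyl-bearing quaternary carbon C3 of the oxane is bonded directly to cyclohexane C1. Its oxygen, two bonds from C1, can carry cyclohexane C2–C3–C4 as a 4-chloroacetoacetate and deliver it through a five-membered ring. Loss of CO2 then removes the tether.
5. Order of rings: γ-lactone plus ring A (step 7), lactone removed (step 8), ring B (step 15). Oxane C3 is set by a Sharpless epoxidation (step 2).

Key step: step 7

Remark: locants follow the name (3S,5R)-5-bromo-3-[(1S,3S,4S)-3-bromo-4-chloro-4-methylcyclohexyl]-6,6-dimethyl-2-methylideneoxan-3-ol; ring A = cyclohexane, ring B = oxane.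

Step 1
Reactants: 1 2-methylidenepropane-1,3-diol
Product: 2 2-{[(4-methoxyphenyl)methoxy]methyl}prop-2-en-1-ol
Conditions: NaH (1.0 equiv), 4-methoxybenzyl chloride, Bu4NI (cat.), THF/DMF, 0 °C → rt
Reagents that add atoms: 4-methoxybenzyl chloride, COc1ccc(CCl)cc1
Why: Williamson etherification of the mono-sodium alkoxide of a symmetrical diol should stop largely at the mono-ether and so distinguishes the two CH2OH arms; no stereocentre is formed.

Step 2
Reactants: 2 2-{[(4-methoxyphenyl)methoxy]methyl}prop-2-en-1-ol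
Product: 3 [(2R)-2-{[(4-methoxyphenyl)methoxy]methyl}oxiran-2-yl]methanol
Conditions: Ti(OiPr)4 (10 mol %), D-(−)-diisopropyl tartrate (12 mol %), tBuOOH, 4 Å MS, CH2Cl2, −20 °C
Reagents that add atoms: tert-butyl hydroperoxide, CC(C)(C)OO
Why: Sharpless asymmetric epoxidation of a 2-substituted allylic alcohol, in which the D-(−)-tartrate should deliver oxygen to the face that gives the (R)-epoxide and thereby sets the later oxane C3.

Step 3
Reactants: 3 [(2R)-2-{[(4-methoxyphenyl)methoxy]methyl}oxiran-2-yl]methanol; 4 (2-methylprop-1-en-1-yl)magnesium bromide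
Product: 5 (2S)-2-{[(4-methoxyphenyl)methoxy]methyl}-5-methylhex-4-ene-1,2-diol
Conditions: 4 (3 equiv), CuI (10 mol %), THF, −30 → 0 °C; then H2O
Reagents that add atoms: none
Why: Copper-catalysed SN2 opening of the 2,2-disubstituted epoxide at its unsubstituted CH2 builds the prenyl chain without touching the C–O bond of the quaternary stereocentre, so its configuration is kept.

Step 4
Reactants: 5 (2S)-2-{[(4-methoxyphenyl)methoxy]methyl}-5-methylhex-4-ene-1,2-diol; 6 (triphenyl-λ5-phosphanylidene)acetaldehyde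
Product: 8 (2E,4S)-4-hydroxy-4-{[(4-methoxyphenyl)methoxy]methyl}-7-methylocta-2,6-dienal, via hydroxy aldehyde 7 (not isolated)
Conditions: TEMPO (10 mol %), PhI(OAc)2, CH2Cl2, rt; then 6, rt → 40 °C
Reagents that add atoms: none
Why: Nitroxyl-catalysed oxidation selects the primary alcohol, and the sensitive α-hydroxy aldehyde 7 is trapped at once in a Wittig olefination whose stabilised ylide should give the E-enal; the stereocentre has no α-hydrogen and cannot epimerise.

Step 5
Reactants: 9 2,2-dimethyl-1,3-dioxane-4,6-dione (Meldrum's acid); 10 chloroacetyl chloride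
Product: 11 5-(2-chloro-1-hydroxyethylidene)-2,2-dimethyl-1,3-dioxane-4,6-dione
Conditions: pyridine, CH2Cl2, 0 °C → rt
Reagents that add atoms: none
Why: C-acylation of Meldrum's acid with an acid chloride gives the enolised acyl derivative, the standard precursor of an acylketene.

Step 6
Reactants: 8 (2E,4S)-4-hydroxy-4-{[(4-methoxyphenyl)methoxy]methyl}-7-methylocta-2,6-dienal; 11 5-(2-chloro-1-hydroxyethylidene)-2,2-dimethyl-1,3-dioxane-4,6-dione
Product: 13 (2E,4S)-4-{[(4-methoxyphenyl)methoxy]methyl}-7-methyl-1-oxoocta-2,6-dien-4-yl 4-chloro-3-oxobutanoate, via chloroacetylketene 12 (not isolated)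
Conditions: toluene, 85 °C
Reagents that add atoms: none
Why: Thermolysis of the acyl Meldrum's acid releases acylketene 12, which even a hindered tertiary alcohol should trap (acylketene acylation) faster than the conjugated aldehyde can, under neutral conditions that leave the enal and the stereocentre untouched.

Step 7
Reactants: 13 (2E,4S)-4-{[(4-methoxyphenyl)methoxy]methyl}-7-methyl-1-oxoocta-2,6-dien-4-yl 4-chloro-3-oxobutanoate
Product: 16 (3S,3aS,7aS)-6-chloro-3-{[(4-methoxyphenyl)methoxy]methyl}-3-(3-methylbut-2-en-1-yl)-3a,4-dihydro-2-benzofuran-1,7(3H,7aH)-dione, via Michael adduct 14 (not isolated), via aldol chlorohydrin 15 (not isolated)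
Conditions: (R)-α,α-diphenylprolinol trimethylsilyl ether (20 mol %), PhCO2H (20 mol %), toluene, rt; then TsOH·H2O (20 mol %), 60 °C, same flask
Reagents that add atoms: none
Why: The secondary amine turns the enal of 13 into an E-iminium ion and the tethered keto ester enol adds to its β-carbon (Michael addition, cyclohexane C1–C2 bond) to give 14; the CH2Cl-derived enol of the same keto ester then attacks the released aldehyde (aldol, C4–C5 bond) to give 15, which TsOH dehydrates to the 2-chloroenone 16. The closest known reaction type is the amine-catalysed domino Michael/aldol reaction of γ-chloro-β-keto esters with enals (formal [3+3] cyclohexanone annulation), run here intramolecularly. The temporary γ-lactone closes 5-exo-trig and ring A closes 6-(enolendo)-exo-trig. The stereocentre at cyclohexane C1 (C3a of 16) is controlled by the diphenyl(silyloxy)methyl group of the (R)-catalyst, which shields one face of the iminium ion, whereas C7a is epimerisable, should settle as the cis-fused lactone and is erased in step 8. The step needs three things: reactivity at a β-carbon next to a fully substituted carbon, secured by the five-membered tether; chemoselectivity between the two nucleophilic carbons, secured by ring size (the doubly activated CH2 reaches only the β-carbon, the CH2Cl carbon only the aldehyde); and dehydration instead of epoxide closure, secured by the acidic medium.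

Step 8
Reactants: 16 (3S,3aS,7aS)-6-chloro-3-{[(4-methoxyphenyl)methoxy]methyl}-3-(3-methylbut-2-en-1-yl)-3a,4-dihydro-2-benzofuran-1,7(3H,7aH)-dione
Product: 18 (5S)-2-chloro-5-{(2S)-2-hydroxy-1-[(4-methoxyphenyl)methoxy]-5-methylhex-4-en-2-yl}cyclohex-2-en-1-one, via β-keto acid 17 (not isolated)
Conditions: LiCl, H2O, DMSO, 120 °C
Reagents that add atoms: none
Why: Krapcho-type dealkoxycarbonylation, in which the tert-alkyl β-keto lactone opens with water to β-keto acid 17 and loses CO2, so the tether and the C7a centre disappear and the tertiary alcohol is freed while cyclohexane C1 is untouched.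

Step 9
Reactants: 18 (5S)-2-chloro-5-{(2S)-2-hydroxy-1-[(4-methoxyphenyl)methoxy]-5-methylhex-4-en-2-yl}cyclohex-2-en-1-one
Product: 19 (5S)-2-chloro-5-{(2S)-1-[(4-methoxyphenyl)methoxy]-5-methyl-2-[(triethylsilyl)oxy]hex-4-en-2-yl}cyclohex-2-en-1-one
Conditions: Et3SiOTf, 2,6-lutidine, CH2Cl2, −78 → 0 °C
Reagents that add atoms: triethylsilyl trifluoromethanesulfonate, CC[Si](CC)(CC)OS(=O)(=O)C(F)(F)F
Why: Silylation with a silyl triflate and a hindered pyridine base is the standard protection of a tertiary alcohol and keeps it out of the enolate, bromolactonisation and methylenation steps.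

Step 10
Reactants: 19 (5S)-2-chloro-5-{(2S)-1-[(4-methoxyphenyl)methoxy]-5-methyl-2-[(triethylsilyl)oxy]hex-4-en-2-yl}cyclohex-2-en-1-one
Product: 21 (2S,5S)-2-chloro-5-{(2S)-1-[(4-methoxyphenyl)methoxy]-5-methyl-2-[(triethylsilyl)oxy]hex-4-en-2-yl}-2-methylcyclohexan-1-one, via lithium chloro enolate 20 (not isolated)
Conditions: LiBH(sBu)3 (1.05 equiv), THF, −78 °C; then MeI, DMPU, −78 → −20 °C
Reagents that add atoms: iodomethane, CI
Why: Proposed new method: 1,4-hydride transfer from the hindered borohydride to the 2-chloroenone (no extra β-substituent) should give the regiodefined chloro enolate 20, which at low temperature has no partner for Darzens or Favorskii chemistry and should be C-methylated along the axial trajectory of the half-chair that keeps the side chain equatorial, so that CH3 ends axial and cis to the side chain and Cl equatorial (2S); the closest known reaction type is the conjugate reduction–alkylation of cyclohexenones with trialkylborohydrides, and axial alkylation of 5-substituted cyclohexanone enolates follows the same stereoelectronic rule.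

Step 11
Reactants: 21 (2S,5S)-2-chloro-5-{(2S)-1-[(4-methoxyphenyl)methoxy]-5-methyl-2-[(triethylsilyl)oxy]hex-4-en-2-yl}-2-methylcyclohexan-1-one
Product: 22 (1R,2S,5S)-2-chloro-5-{(2S)-1-[(4-methoxyphenyl)methoxy]-5-methyl-2-[(triethylsilyl)oxy]hex-4-en-2-yl}-2-methylcyclohexan-1-ol
Conditions: LiBH(sBu)3, THF, −78 °C; then H2O
Reagents that add atoms: none
Why: Ketone reduction with a bulky trialkylborohydride proceeds by equatorial attack, as with 2,2-disubstituted cyclohexanones, and should give the axial alcohol (1R), cis to the equatorial chlorine so that no epoxide can form.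

Step 12
Reactants: 22 (1R,2S,5S)-2-chloro-5-{(2S)-1-[(4-methoxyphenyl)methoxy]-5-methyl-2-[(triethylsilyl)oxy]hex-4-en-2-yl}-2-methylcyclohexan-1-ol
Product: 23 triethyl({(2S)-2-[(1S,3S,4S)-3-bromo-4-chloro-4-methylcyclohexyl]-1-[(4-methoxyphenyl)methoxy]-5-methylhex-4-en-2-yl}oxy)silane
Conditions: PPh3, CBr4, CH2Cl2, 0 °C → reflux
Reagents that add atoms: carbon tetrabromide, BrC(Br)(Br)Br
Why: Appel reaction, in which SN2 displacement of the axial oxyphosphonium group by bromide inverts the carbinol carbon and should give the equatorial bromide (3S), trans to chlorine and cis to the side chain; this displacement has precedent for axial cyclohexanols flanked by a quaternary carbon.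

Step 13
Reactants: 23 triethyl({(2S)-2-[(1S,3S,4S)-3-bromo-4-chloro-4-methylcyclohexyl]-1-[(4-methoxyphenyl)methoxy]-5-methylhex-4-en-2-yl}oxy)silane
Product: 24 (2S)-2-[(1S,3S,4S)-3-bromo-4-chloro-4-methylcyclohexyl]-5-methyl-2-[(triethylsilyl)oxy]hex-4-en-1-ol
Conditions: DDQ, CH2Cl2/pH 7 buffer, 0 °C
Reagents that add atoms: none
Why: Oxidative cleavage of the 4-methoxybenzyl ether with DDQ is neutral and orthogonal to the silyl ether, the alkene and the alkyl halides.

Step 14
Reactants: 24 (2S)-2-[(1S,3S,4S)-3-bromo-4-chloro-4-methylcyclohexyl]-5-methyl-2-[(triethylsilyl)oxy]hex-4-en-1-ol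
Product: 25 (2S)-2-[(1S,3S,4S)-3-bromo-4-chloro-4-methylcyclohexyl]-5-methyl-2-[(triethylsilyl)oxy]hex-4-enoic acid
Conditions: TEMPO (20 mol %), PhI(OAc)2 (2.2 equiv), MeCN/H2O, rt
Reagents that add atoms: water, O
Why: Nitroxyl-catalysed oxidation in aqueous acetonitrile takes the primary alcohol through the aldehyde hydrate to the acid without touching the trisubstituted alkene or the halides.

Step 15
Reactants: 25 (2S)-2-[(1S,3S,4S)-3-bromo-4-chloro-4-methylcyclohexyl]-5-methyl-2-[(triethylsilyl)oxy]hex-4-enoic acid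
Product: 26 (3S,5R)-5-bromo-3-[(1S,3S,4S)-3-bromo-4-chloro-4-methylcyclohexyl]-6,6-dimethyl-3-[(triethylsilyl)oxy]oxan-2-one
Conditions: NBS, MeCN, −20 → 0 °C, dark
Reagents that add atoms: N-bromosuccinimide, O=C1CCC(=O)N1Br
Why: Bromolactonisation, in which the carboxyl group opens the bromonium ion at the tertiary carbon (6-endo, Markovnikov) in a chair-like transition state with the cyclohexyl group equatorial and the silyloxy group axial, and anti addition places bromine equatorial, cis to the cyclohexyl group (5R).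

Step 16
Reactants: 26 (3S,5R)-5-bromo-3-[(1S,3S,4S)-3-bromo-4-chloro-4-methylcyclohexyl]-6,6-dimethyl-3-[(triethylsilyl)oxy]oxan-2-one
Product: 28 (3S,5R)-5-bromo-3-[(1S,3S,4S)-3-bromo-4-chloro-4-methylcyclohexyl]-6,6-dimethyl-2-methylideneoxan-3-ol, via triethylsilyl ether 27 (not isolated)
Conditions: Cp2TiMe2 (3 equiv), toluene, 70 °C, dark; then Bu4NF, THF, 0 °C
Reagents that add atoms: dimethyltitanocene Cp2TiMe2, [CH3-].[CH3-].[Ti+4].[cH-]1cccc1.[cH-]1cccc1
Why: Petasis methylenation should convert the lactone carbonyl into the exocyclic enol ether under non-basic, Lewis-acid-free conditions that alkyl halides tolerate (no endocyclic isomer is possible because oxane C3 bears no hydrogen), and fluoride then removes the silyl group without acid.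

**Compound list**
1 | 2-methylidenepropane-1,3-diol | C=C(CO)CO | starting material
2 | 2-{[(4-methoxyphenyl)methoxy]methyl}prop-2-en-1-ol | C=C(CO)COCc1ccc(OC)cc1 | intermediate
3 | [(2R)-2-{[(4-methoxyphenyl)methoxy]methyl}oxiran-2-yl]methanol | OC[C@]1(COCc2ccc(OC)cc2)CO1 | intermediate
4 | (2-methylprop-1-en-1-yl)magnesium bromide | CC(C)=C[Mg]Br | starting material
5 | (2S)-2-{[(4-methoxyphenyl)methoxy]methyl}-5-methylhex-4-ene-1,2-diol | CC(C)=CC[C@](COCc1ccc(OC)cc1)(O)CO | intermediate
6 | (triphenyl-λ5-phosphanylidene)acetaldehyde | O=CC=P(c1ccccc1)(c1ccccc1)c1ccccc1 | starting material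
7 | (2R)-2-hydroxy-2-{[(4-methoxyphenyl)methoxy]methyl}-5-methylhex-4-enal | CC(C)=CC[C@](COCc1ccc(OC)cc1)(O)C=O | intermediate
8 | (2E,4S)-4-hydroxy-4-{[(4-methoxyphenyl)methoxy]methyl}-7-methylocta-2,6-dienal | CC(C)=CC[C@](COCc1ccc(OC)cc1)(O)/C=C/C=O | intermediate
9 | 2,2-dimethyl-1,3-dioxane-4,6-dione (Meldrum's acid) | CC1(C)OC(=O)CC(=O)O1 | starting material
10 | chloroacetyl chloride | ClCC(=O)Cl | starting material
11 | 5-(2-chloro-1-hydroxyethylidene)-2,2-dimethyl-1,3-dioxane-4,6-dione | CC1(C)OC(=O)C(=C(O)CCl)C(=O)O1 | intermediate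
12 | 4-chlorobut-1-ene-1,3-dione (chloroacetylketene) | O=C=CC(=O)CCl | intermediate
13 | (2E,4S)-4-{[(4-methoxyphenyl)methoxy]methyl}-7-methyl-1-oxoocta-2,6-dien-4-yl 4-chloro-3-oxobutanoate | CC(C)=CC[C@](COCc1ccc(OC)cc1)(OC(=O)CC(=O)CCl)/C=C/C=O | intermediate
14 | [(2S,3S)-4-(chloroacetyl)-2-{[(4-methoxyphenyl)methoxy]methyl}-2-(3-methylbut-2-en-1-yl)-5-oxooxolan-3-yl]acetaldehyde (C4 epimerisable) | CC(C)=CC[C@]1(COCc2ccc(OC)cc2)OC(=O)C(C(=O)CCl)[C@@H]1CC=O | intermediate
15 | (3S,3aS)-6-chloro-5-hydroxy-3-{[(4-methoxyphenyl)methoxy]methyl}-3-(3-methylbut-2-en-1-yl)hexahydro-2-benzofuran-1,7-dione (C5, C6, C7a unassigned) | CC(C)=CC[C@]1(COCc2ccc(OC)cc2)OC(=O)C2[C@@H]1CC(O)C(Cl)C2=O | intermediate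
16 | (3S,3aS,7aS)-6-chloro-3-{[(4-methoxyphenyl)methoxy]methyl}-3-(3-methylbut-2-en-1-yl)-3a,4-dihydro-2-benzofuran-1,7(3H,7aH)-dione (cis-fused) | CC(C)=CC[C@]1(COCc2ccc(OC)cc2)OC(=O)[C@H]2[C@@H]1CC=C(Cl)C2=O | intermediate
17 | (6S)-3-chloro-6-{(2S)-2-hydroxy-1-[(4-methoxyphenyl)methoxy]-5-methylhex-4-en-2-yl}-2-oxocyclohex-3-ene-1-carboxylic acid (C1 unassigned) | CC(C)=CC[C@](COCc1ccc(OC)cc1)(O)[C@H]1CC=C(Cl)C(=O)C1C(=O)O | intermediate
18 | (5S)-2-chloro-5-{(2S)-2-hydroxy-1-[(4-methoxyphenyl)methoxy]-5-methylhex-4-en-2-yl}cyclohex-2-en-1-one | CC(C)=CC[C@](COCc1ccc(OC)cc1)(O)[C@H]1CC=C(Cl)C(=O)C1 | intermediate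
19 | (5S)-2-chloro-5-{(2S)-1-[(4-methoxyphenyl)methoxy]-5-methyl-2-[(triethylsilyl)oxy]hex-4-en-2-yl}cyclohex-2-en-1-one | CC(C)=CC[C@](COCc1ccc(OC)cc1)(O[Si](CC)(CC)CC)[C@H]1CC=C(Cl)C(=O)C1 | intermediate
20 | lithium (5S)-2-chloro-5-{(2S)-1-[(4-methoxyphenyl)methoxy]-5-methyl-2-[(triethylsilyl)oxy]hex-4-en-2-yl}cyclohex-1-en-1-olate | CC(C)=CC[C@](COCc1ccc(OC)cc1)(O[Si](CC)(CC)CC)[C@H]1CCC(Cl)=C([O-])C1.[Li+] | intermediate
21 | (2S,5S)-2-chloro-5-{(2S)-1-[(4-methoxyphenyl)methoxy]-5-methyl-2-[(triethylsilyl)oxy]hex-4-en-2-yl}-2-methylcyclohexan-1-one | CC(C)=CC[C@](COCc1ccc(OC)cc1)(O[Si](CC)(CC)CC)[C@H]1CC[C@](C)(Cl)C(=O)C1 | intermediate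
22 | (1R,2S,5S)-2-chloro-5-{(2S)-1-[(4-methoxyphenyl)methoxy]-5-methyl-2-[(triethylsilyl)oxy]hex-4-en-2-yl}-2-methylcyclohexan-1-ol | CC(C)=CC[C@](COCc1ccc(OC)cc1)(O[Si](CC)(CC)CC)[C@H]1CC[C@](C)(Cl)[C@H](O)C1 | intermediate
23 | triethyl({(2S)-2-[(1S,3S,4S)-3-bromo-4-chloro-4-methylcyclohexyl]-1-[(4-methoxyphenyl)methoxy]-5-methylhex-4-en-2-yl}oxy)silane | CC(C)=CC[C@](COCc1ccc(OC)cc1)(O[Si](CC)(CC)CC)[C@H]1CC[C@](C)(Cl)[C@@H](Br)C1 | intermediate
24 | (2S)-2-[(1S,3S,4S)-3-bromo-4-chloro-4-methylcyclohexyl]-5-methyl-2-[(triethylsilyl)oxy]hex-4-en-1-ol | CC(C)=CC[C@](CO)(O[Si](CC)(CC)CC)[C@H]1CC[C@](C)(Cl)[C@@H](Br)C1 | intermediate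
25 | (2S)-2-[(1S,3S,4S)-3-bromo-4-chloro-4-methylcyclohexyl]-5-methyl-2-[(triethylsilyl)oxy]hex-4-enoic acid | CC(C)=CC[C@](C(=O)O)(O[Si](CC)(CC)CC)[C@H]1CC[C@](C)(Cl)[C@@H](Br)C1 | intermediate
26 | (3S,5R)-5-bromo-3-[(1S,3S,4S)-3-bromo-4-chloro-4-methylcyclohexyl]-6,6-dimethyl-3-[(triethylsilyl)oxy]oxan-2-one | O=C1OC(C)(C)[C@H](Br)C[C@]1(O[Si](CC)(CC)CC)[C@H]1CC[C@](C)(Cl)[C@@H](Br)C1 | intermediate
27 | {[(3S,5R)-5-bromo-3-[(1S,3S,4S)-3-bromo-4-chloro-4-methylcyclohexyl]-6,6-dimethyl-2-methylideneoxan-3-yl]oxy}(triethyl)silane | C=C1OC(C)(C)[C@H](Br)C[C@]1(O[Si](CC)(CC)CC)[C@H]1CC[C@](C)(Cl)[C@@H](Br)C1 | intermediate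
28 | (3S,5R)-5-bromo-3-[(1S,3S,4S)-3-bromo-4-chloro-4-methylcyclohexyl]-6,6-dimethyl-2-methylideneoxan-3-ol | C=C1OC(C)(C)[C@H](Br)C[C@]1(O)[C@H]1CC[C@](C)(Cl)[C@@H](Br)C1 | target

Total step count: 16. Longest linear sequence: 15 (steps 1–4 and 6–16; step 5 is a side branch).

**Steps most likely to fail**

1. **Step 10 (labelled step).**
 - Risk: after hydride transfer the chloro enolate stays complexed to the trialkylborane and may alkylate too slowly. Proton exchange with the product, loss of chloride or attack from the equatorial side would then erode yield and selectivity.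
 - Fallback: it sets out from 19 and uses known operations. Rhodium-catalysed 1,4-hydrosilylation (Et3SiH, RhCl(PPh3)3, benzene, 50 °C) would give the isolable 2-chloro triethylsilyl enol ether F1. MeLi in THF at 0 °C would regenerate from it the borane-free lithium enolate 20 (regiospecific enolate generation from a silyl enol ether). Methylation with MeI/DMPU returns to the route at 21.

2. **Step 7.**
 - Risk: conjugate addition next to the fully substituted carbon may be slow, and the resident stereocentre may oppose the catalyst, giving poor facial selectivity. The aldol stage may also stall or be diverted by displacement of chloride.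
 - Fallback: it sets out from 8 and replaces the aldol closure by an irreversible olefination. Meldrum's acid 9 would be acylated with 2-chloro-2-(diethoxyphosphoryl)acetic acid (DCC, DMAP) to the phosphonate-bearing acyl Meldrum's acid F2. Heating F2 with 8 in toluene would give the chlorophosphono keto ester F3. The amine-catalysed (or Cs2CO3-mediated) 5-exo Michael cyclisation would stop at the lactone aldehyde phosphonate F4, where diastereomers can be separated. An intramolecular Horner–Wadsworth–Emmons reaction (LiCl, DBU, MeCN, rt) would then close ring A and come back to the route at 16.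

3. **Step 12.**
 - Risk: elimination toward cyclohexane C2 through the anti-periplanar axial hydrogen, or no substitution because the backside of the carbinol carbon is flanked by the axial methyl group.
 - Fallback: it sets out from 22 and separates activation from displacement. Tf2O and pyridine in CH2Cl2 at −30 °C would give the axial triflate F5. LiBr in acetone/DMPU at 0 °C, a non-basic medium, should displace it with inversion and come back to the route at 23.

**Further compounds**
F1 | step 10 | {[(5S)-2-chloro-5-{(2S)-1-[(4-methoxyphenyl)methoxy]-5-methyl-2-[(triethylsilyl)oxy]hex-4-en-2-yl}cyclohex-1-en-1-yl]oxy}(triethyl)silane | CC(C)=CC[C@](COCc1ccc(OC)cc1)(O[Si](CC)(CC)CC)[C@H]1CCC(Cl)=C(O[Si](CC)(CC)CC)C1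
F2 | step 7 | 5-[2-chloro-2-(diethoxyphosphoryl)-1-hydroxyethylidene]-2,2-dimethyl-1,3-dioxane-4,6-dione | CCOP(=O)(OCC)C(Cl)C(O)=C1C(=O)OC(C)(C)OC1=O
F3 | step 7 | (2E,4S)-4-{[(4-methoxyphenyl)methoxy]methyl}-7-methyl-1-oxoocta-2,6-dien-4-yl 4-chloro-4-(diethoxyphosphoryl)-3-oxobutanoate | CC(C)=CC[C@](COCc1ccc(OC)cc1)(OC(=O)CC(=O)C(Cl)P(=O)(OCC)OCC)/C=C/C=O
F4 | step 7 | diethyl {1-chloro-2-[(4S,5S)-5-{[(4-methoxyphenyl)methoxy]methyl}-5-(3-methylbut-2-en-1-yl)-2-oxo-4-(2-oxoethyl)oxolan-3-yl]-2-oxoethyl}phosphonate | CC(C)=CC[C@]1(COCc2ccc(OC)cc2)OC(=O)C(C(=O)C(Cl)P(=O)(OCC)OCC)[C@@H]1CC=O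
F5 | step 12 | (1R,2S,5S)-2-chloro-5-{(2S)-1-[(4-methoxyphenyl)methoxy]-5-methyl-2-[(triethylsilyl)oxy]hex-4-en-2-yl}-2-methylcyclohexyl trifluoromethanesulfonate | CC(C)=CC[C@](COCc1ccc(OC)cc1)(O[Si](CC)(CC)CC)[C@H]1CC[C@](C)(Cl)[C@H](OS(=O)(=O)C(F)(F)F)C1
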